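**The choice.** I had to send one charge either through a stirred tank or into a closed flask, and I reckoned both through one rate.

| setting | dusk | autumn |
|---|---|---|
| substrate | 0.30 M | 0.30 M |
| remark | one stirred flow tank at steady state, fed with the mixture as stated, mean residence time 50 h | a closed flask charged with all of it at once and left for 50 h |
| time |  | 50 h |

    intermediate ⇌ target (K1 = 2.1, k1 = 0.044 /h)
    target → over-reaction product (k2 = 0.0044 /h)
    substrate → intermediate (k3 = 0.037 /h)

1. the set-up with the highest amount of target at the outlet or at the end, in percent of the substrate put in ("none" if the first two lie within 2 percentage points) (dusk / autumn / none)
2. amount of target at the outlet or at the end, in percent of the substrate put in, dusk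
3. amount of target at the outlet or at the end, in percent of the substrate put in, autumn

**The rate.** Let λ be the relaxation rate of intermediate and target, the forward constant plus the back constant: λ = 0.0650 /h. Its half-life is 10.7 h, shorter than the 50 h on hand. Let S be the fraction of the charge that has left substrate. Target then gains at the forward constant times S and loses at λ times target. I set over-reaction aside, its half-life of 160 h being longer than 50 h.

**The curve.** In autumn, target starts flat, for the charge holds substrate and no intermediate. Substrate falls with a half-life of 19 h, so S bends over, and target trails it by about 1/λ = 15.4 h. With over-reaction set aside, the level it runs towards is 67.7% of the charge. At 50 h, I reckoned substrate at 15.7% and, still with over-reaction set aside, target at 46.5%.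

**The tank.** In dusk, with τ the residence time, S is constant, with 35.1% of the substrate left. Washout adds 1/τ to λ, which gives target 33.6%. The gap of 13 percentage points exceeds the margin, so I chose autumn, knowing both figures leave over-reaction out.

**The forecast.** The forecast, below my figures, named autumn with 28.8% for dusk and 42.6% for autumn, holding that “the tank runs entirely at outlet conditions”.

**The run.** Dusk gave 28.8% and autumn 42.6%. In autumn, substrate fed intermediate throughout, with 15.7% standing at 50.0 h, and target drew level with intermediate at 42.5 h, while over-reaction product reached 4.69%. Taking that from my figure leaves 41.8%. The same λ, applied to autumn read at 30 h, gives 28.6%; taking off the 1.55% of over-reaction product leaves 27.1%, and that reading held 27.3% of target.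

Its constants are made up; the flask was simulated.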